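**Remark on numbering.** Germacrane-type locants are used throughout: C1 is the enol-ether carbon bonded to the ring oxygen and to C10, C2 its olefinic CH, C3 the ring CH2, C4 the oxygen-bearing quaternary carbon (methyl C15), C5 the exocyclic olefinic CH. C6, C7, C11 and C12 are the γ-, β-, α- and carbonyl carbons of the butenolide, C8 is CH(OAc), C9 is CH2, C10 is C(OH)CH3 (methyl C14) and C13 is CH2OAc. In these locants the target is (4S,8S,10S,5E).

**Assumption.** 4-[(tert-Butyldimethylsilyl)oxy]but-2-yn-1-ol (1) and (R)-2-methylglycidol (7) are taken as purchasable; 1 is otherwise one monosilylation away from but-2-yne-1,4-diol.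

## Structural features

The target is a sesquiterpenoid whose ten-membered carbocycle C1–C10 is bridged by an oxygen between C1 and C4. This bridge creates a 2,3-dihydrofuran (O, C1=C2, C3, C4) and a nine-membered oxacycle (O–C1–C10–C9–C8–C7–C6–C5–C4). A butenolide (C6, C7, C11, C12, lactone O) is fused at C6–C7 and carries the acetoxymethyl carbon C13 on C11. The C5=C6 olefin is exocyclic to the lactone but endocyclic to the medium ring, so C4 and C7 are cis on it (5E); an open-chain γ-alkylidene butenolide prefers the opposite geometry. There are three stereocenters: the quaternary ether carbon C4, the tertiary carbinol C10 and the acetoxy carbon C8. C8 and C10 are 1,3-anti across C9, whereas C4 is separated from C10 by the planar O–C1=C2 unit and cannot be relayed from it. Fragile groups are the bridgehead enol ether next to the tertiary C10 alcohol (acid), the dienyl lactone (base, nucleophiles), and the C13 acetate, which any dienolate of the lactone would expel. The real difficulty is the strained medium ring with three sp2 carbons inside it and a contra-thermodynamic olefin geometry. The key step exploits the acidity of the butenolide γ-carbon C6 and the fact that C5=C6 is the one bond whose geometry the nine-membered ring itself dictates.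

## Logic of the disconnections

In one sentence: the nine-membered ring of 18 is closed at the C5=C6 enol-lactone olefin by a vinylogous aldol condensation within 15, an open-chain compound in which dihydrofuran and butenolide are joined only through C8–C10.

**20 to 19 to 18.** The C13 O–acyl bond and the two O–Si bonds are cut last. An acyloxy group on C13 would be expelled by the C6-centred dienolate that the key step needs, so C13 carries a silyl ether until the γ-hydrogens are gone. The forward steps must desilylate without acid (enol ether) or strong base (dienyl lactone), then acylate only the primary hydroxyl.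

**18 to 15 (key disconnection).** The C5=C6 double bond is cut into a C5 aldehyde and the γ-CH2 of a butenolide. The cut removes the medium ring, the bridged bicycle and the strained olefin together. It leaves an open chain with two ordinary five-membered rings and the three stereocenters already in place. The forward step must close a nine-membered ring against intermolecular aldol addition. It need not control the two transient stereocenters at C5 and C6 or the olefin geometry, which the ring imposes.

**15 to 14 to 13.** The C5 oxidation level and the O–Si bond at C5 are adjusted. The aldehyde is unmasked only after the enol ether exists, because a free C5 hydroxyl would compete for the alkyne in the ring closure of 12. The forward steps must work under non-acidic conditions.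

**13 to 12.** The O–C1 bond of the dihydrofuran is cut to the tertiary C4 hydroxyl and a C1≡C2 alkyne. This replaces an acid-labile enol ether by a robust alkyne for the fragment union and puts no stereocenter at stake. The forward step must direct the C4 oxygen to C1 (5-endo-dig) while the C8 oxygen is blocked.

**12 to 11 to 9 + 6.** The O8–acyl bond is cut, then the C1–C10 bond between an acetylide and a methyl ketone. This divides the chain into a C5 alkynol carrying C4 and a butenolide ketone carrying C8. The forward addition must create C10 with 1,3-anti induction from the C8 hydroxyl and must not deprotonate the lactone.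

**6 to 5 to 4.** The C8–C9 bond is cut (aldol, acetone as C9–C10–C14), then the C8 carbonyl is traced to a vinyl group. The forward aldol must set C8 by catalyst control.

**4 to 1.** Three bonds around the butenolide are cut at once: C7–C8 (vinyl), C11–C12 (carbon dioxide) and the lactone O–C12. The forward step must add carbon to both alkyne carbons with defined regiochemistry and with anti geometry, so that the acid lactonises.

**9 to 8 to 7.** The O–Si bond and then the C2–C3 bond are cut to an acetylide and the epoxide of a glycidol. C4 is taken from the chiral pool because nothing in the target can relay to it. The forward opening must occur at the unsubstituted epoxide carbon.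

## Other disconnections considered

**Alternative 1:** Cut C7–C8, the bond most chemists would cut first. The forward key step is an intramolecular Nozaki–Hiyama–Kishi addition (CrCl2, cat. NiCl2) of the C7 vinyl iodide of seco-aldehyde A1 to its C8 aldehyde, followed by acetylation. The chosen plan is preferred on three grounds. A1 must hold the C5=C6 olefin in the E form before any ring exists, and in an open chain this is the disfavoured isomer of a γ-alkylidene butenolide. The C8 carbinol would be created in the ring closure with no control element other than an unknown ring conformation. The β-iodo dienyl lactone would have to survive the whole assembly, so the route is not shorter.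

**Alternative 2:** Cut both heterocycles back to a carbocycle and reconnect C1 to C6. The forward key step is ozonolysis of the tetrasubstituted C1=C6 bond of cadinene-type octalin A2 to the ten-membered 1,6-dione A3. The C1 carbonyl of A3 would be captured by the C4 hydroxyl (hemiketal, then dehydration) and the C6 carbonyl by the C12 carboxyl (enol lactonisation). The medium ring would appear without macrocyclisation, which is attractive. However, C4 lies in ring A of A2, across the planar ring-fusion olefin from C8 and C10 in ring B. No relay is possible, so both rings would need independent asymmetric construction and a union through a tetrasubstituted alkene. Ozone would also have to distinguish C1=C6 from C7=C11, and A3 is a 1,6-dione with a β-hydroxy ketone (C4–C5–C6), open to transannular aldol closure and retro-aldol cleavage. The plan is longer and more fragile.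

**Alternative 3:** Cut C4–C5 and add a temporary C1–C6 bond. The forward key step is an intramolecular Diels–Alder reaction of the 2-methylfuran in A4 with the exocyclic bromomethylene of its butenolide, giving oxanorbornene A5 (C4–C5 and C1–C6 formed, C4 set). Hydrogenation of C2=C3 and a Grob-type fragmentation of C1–C6 (bridging oxygen pushes, bromide leaves from C5) would then release the ten-membered ring with enol ether and E-alkylidene lactone. The idea is appealing because 2-methylfuran supplies C1–C4 and no macrocyclisation is needed. Three structural arguments speak against it. In A5 the exo-fused cyclohexane is locked in one chair, and the (4S,10S) relationship places the C10 methyl axial, syn to the axial C8 acetate and to the lactone oxygen on C6, so the cycloaddition is stereochemically mismatched. The reversible furan cycloaddition must join two fully substituted carbons (C1 and C6). The C1–C6 and C5–Br bonds cannot become antiperiplanar in the bicyclo[2.2.1] frame, so the fragmentation could only be stepwise. The chosen plan takes C4 from the chiral pool and uses only established reaction types.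

Key step: step 11

## Route

Step 1
Reactants: 1 4-[(tert-butyldimethylsilyl)oxy]but-2-yn-1-ol
Product: 4 3-{[(tert-butyldimethylsilyl)oxy]methyl}-4-ethenylfuran-2(5H)-one, via alkenylmagnesium alkoxide 2 (not isolated), via bromomagnesium carboxylate 3 (not isolated)
Conditions: CH2=CHMgBr (3.5 equiv), CuI (10 mol %), THF, −20 °C to rt; then CO2 (1 atm), 0 °C; aq. NH4Cl, then citric acid to pH 4
Reagents that add atoms: vinylmagnesium bromide C=C[Mg]Br; carbon dioxide O=C=O
Why: Copper-catalysed anti-carbomagnesiation of the propargylic magnesium alkoxide places the vinyl group on the alkyne carbon next to the carbinol (C7) and magnesium on the distal carbon (C11) in a five-membered chelate, so carboxylation should give the (Z)-γ-hydroxy acid, which lactonises on acidification; three components thus fix the fully substituted C7=C11 olefin and the regiochemistry of the butenolide in one operation.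

Step 2
Reactants: 4 3-{[(tert-butyldimethylsilyl)oxy]methyl}-4-ethenylfuran-2(5H)-one
Product: 5 4-{[(tert-butyldimethylsilyl)oxy]methyl}-5-oxo-2,5-dihydrofuran-3-carbaldehyde
Conditions: O3, CH2Cl2, −78 °C (Sudan Red 7B end point); Me2S, −78 °C to 0 °C; used crude
Reagents that add atoms: ozone [O-][O+]=O
Why: Ozonolysis with reductive work-up; ozone should attack the terminal vinyl group of the dienyl lactone much faster than the tetrasubstituted, carbonyl-conjugated ring olefin, and the indicator stops the reaction before over-oxidation.

Step 3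
Reactants: 5 4-{[(tert-butyldimethylsilyl)oxy]methyl}-5-oxo-2,5-dihydrofuran-3-carbaldehyde
Product: 6 3-{[(tert-butyldimethylsilyl)oxy]methyl}-4-[(1S)-1-hydroxy-3-oxobutyl]furan-2(5H)-one
Conditions: D-proline (30 mol %), acetone/DMSO 1:4, 4 °C
Reagents that add atoms: acetone CC(C)=O
Why: Enamine-mediated direct asymmetric aldol reaction of acetone; the carboxylic acid of D-proline should guide the enamine to the si face of the aldehyde through the hydrogen-bonded chair-like transition state and so set C8 as S, while the fully substituted β-carbon of this enal blocks conjugate addition of the catalyst.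

Step 4
Reactants: 7 [(2R)-2-methyloxiran-2-yl]methanol
Product: 8 (2S)-2-methylpent-4-yne-1,2-diol
Conditions: LiC≡CH·H2NCH2CH2NH2 (3 equiv), DMSO, 0 °C to rt
Reagents that add atoms: lithium acetylide–ethylenediamine complex [Li]C#C.NCCN
Why: SN2 opening of the 2,2-disubstituted epoxide at its unsubstituted carbon (C3) by acetylide; no bond to the quaternary carbon C4 is broken, and the Payne rearrangement of the intermediate alkoxide is degenerate here (it returns the same enantiomer), so the chiral-pool configuration should be carried into C4 unchanged.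

Step 5
Reactants: 8 (2S)-2-methylpent-4-yne-1,2-diol
Product: 9 (2S)-2-methyl-1-[(triethylsilyl)oxy]pent-4-yn-2-ol
Conditions: Et3SiCl (1.05 equiv), imidazole, CH2Cl2, −40 °C
Reagents that add atoms: chlorotriethylsilane CC[Si](Cl)(CC)CC
Why: Silylation selective for the primary hydroxyl; the tertiary C4 hydroxyl stays free for the ring closure of step 8, and the triethylsilyl group is chosen to be cleavable later beside the tert-butyldimethylsilyl ether.

Step 6
Reactants: 9 (2S)-2-methyl-1-[(triethylsilyl)oxy]pent-4-yn-2-ol; 6 3-{[(tert-butyldimethylsilyl)oxy]methyl}-4-[(1S)-1-hydroxy-3-oxobutyl]furan-2(5H)-one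
Product: 11 3-{[(tert-butyldimethylsilyl)oxy]methyl}-4-[(1S,3S,7S)-1,3,7-trihydroxy-3,7-dimethyl-8-[(triethylsilyl)oxy]oct-4-yn-1-yl]furan-2(5H)-one, via alkynylcerium dichloride 10 (not isolated)
Conditions: 9 (2.5 equiv), n-BuLi (5.0 equiv), THF, −78 °C; anhydrous CeCl3 (2.6 equiv), −78 °C; then 6 (1 equiv), −78 °C; aq. NH4Cl; excess 9 recovered
Reagents that add atoms: none
Why: Organocerium addition to a ketone; the low basicity of the cerium acetylide should spare the acidic γ-position and the lactone carbonyl, the first equivalent converts the C8 hydroxyl into a cerium alkoxide that chelates the C10 carbonyl in a six-membered ring, and a second equivalent attacks this chelate from its open face (Cram chelate model for 1,3-induction), which should give the 1,3-anti diol with C10 as S.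

Step 7
Reactants: 11 3-{[(tert-butyldimethylsilyl)oxy]methyl}-4-[(1S,3S,7S)-1,3,7-trihydroxy-3,7-dimethyl-8-[(triethylsilyl)oxy]oct-4-yn-1-yl]furan-2(5H)-one
Product: 12 (1S,3S,7S)-1-(4-{[(tert-butyldimethylsilyl)oxy]methyl}-5-oxo-2,5-dihydrofuran-3-yl)-3,7-dihydroxy-3,7-dimethyl-8-[(triethylsilyl)oxy]oct-4-yn-1-yl acetate
Conditions: Ac2O (1.5 equiv), pyridine, CH2Cl2, 0 °C to rt (no DMAP)
Reagents that add atoms: acetic anhydride CC(=O)OC(C)=O
Why: Acylation in which only the secondary C8 hydroxyl should react, both tertiary alcohols being inert without an acyl-transfer catalyst; the acetate is the group of the target and also keeps the C8 oxygen from a 5-exo-dig attack on the alkyne in step 8.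

Step 8
Reactants: 12 (1S,3S,7S)-1-(4-{[(tert-butyldimethylsilyl)oxy]methyl}-5-oxo-2,5-dihydrofuran-3-yl)-3,7-dihydroxy-3,7-dimethyl-8-[(triethylsilyl)oxy]oct-4-yn-1-yl acetate
Product: 13 (1S,3S)-1-(4-{[(tert-butyldimethylsilyl)oxy]methyl}-5-oxo-2,5-dihydrofuran-3-yl)-3-hydroxy-3-[(5S)-5-methyl-5-{[(triethylsilyl)oxy]methyl}-4,5-dihydrofuran-2-yl]butyl acetate
Conditions: Ph3PAuNTf2 (2 mol %), THF, 4 Å MS, 0 °C; quench with Et3N
Reagents that add atoms: none
Why: Gold-catalysed 5-endo-dig hydroalkoxylation (cycloisomerisation of a homopropargylic alcohol): the tertiary C4 hydroxyl should add to C1 of the activated alkyne anti to the metal and protodeauration gives the C1=C2 enol ether; no stereocenter is formed, the 4-exo mode is not viable, and the primary and C8 oxygens are masked.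

Step 9
Reactants: 13 (1S,3S)-1-(4-{[(tert-butyldimethylsilyl)oxy]methyl}-5-oxo-2,5-dihydrofuran-3-yl)-3-hydroxy-3-[(5S)-5-methyl-5-{[(triethylsilyl)oxy]methyl}-4,5-dihydrofuran-2-yl]butyl acetate
Product: 14 (1S,3S)-1-(4-{[(tert-butyldimethylsilyl)oxy]methyl}-5-oxo-2,5-dihydrofuran-3-yl)-3-hydroxy-3-[(5S)-5-(hydroxymethyl)-5-methyl-4,5-dihydrofuran-2-yl]butyl acetate
Conditions: HF·pyridine, pyridine (large excess), THF, 0 °C
Reagents that add atoms: none
Why: Fluoride cleavage of the primary triethylsilyl ether, which should be much faster than that of the bulkier primary tert-butyldimethylsilyl ether; the excess of pyridine keeps the medium too weakly acidic to protonate the enol ether.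

Step 10
Reactants: 14 (1S,3S)-1-(4-{[(tert-butyldimethylsilyl)oxy]methyl}-5-oxo-2,5-dihydrofuran-3-yl)-3-hydroxy-3-[(5S)-5-(hydroxymethyl)-5-methyl-4,5-dihydrofuran-2-yl]butyl acetate
Product: 15 (1S,3S)-1-(4-{[(tert-butyldimethylsilyl)oxy]methyl}-5-oxo-2,5-dihydrofuran-3-yl)-3-[(5S)-5-formyl-5-methyl-4,5-dihydrofuran-2-yl]-3-hydroxybutyl acetate
Conditions: SO3·pyridine, DMSO, i-Pr2NEt, CH2Cl2, −10 °C
Reagents that add atoms: none
Why: Parikh–Doering oxidation under basic conditions, compatible with the enol ether; the aldehyde has a quaternary α-carbon, so it can neither epimerise nor enolise.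

Step 11
Reactants: 15 (1S,3S)-1-(4-{[(tert-butyldimethylsilyl)oxy]methyl}-5-oxo-2,5-dihydrofuran-3-yl)-3-[(5S)-5-formyl-5-methyl-4,5-dihydrofuran-2-yl]-3-hydroxybutyl acetate
Product: 18 (4S,8S,10S,5E)-8-acetoxy-13-[(tert-butyldimethylsilyl)oxy]-10-[(trimethylsilyl)oxy]-1,4-epoxygermacra-1,5,7(11)-trien-12,6-olide, via bis-silylated silyloxyfuran 16 (not isolated), via silylated aldol lactones 17 (not isolated)
Conditions: Me3SiOTf (4 equiv), Et3N (6 equiv), CH2Cl2, 0 °C, syringe-pump addition of 15 over 10 h to 1 mM final concentration; then DBU (5 equiv), 0 °C to rt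
Reagents that add atoms: trimethylsilyl trifluoromethanesulfonate C[Si](C)(C)OS(=O)(=O)C(F)(F)F
Why: Me3SiOTf/Et3N should silylate the tertiary C10 hydroxyl and turn the butenolide into the 2-silyloxyfuran 16, whose only unsubstituted ring position is C6. The silyl triflate then activates the C5 aldehyde and C6 attacks it in an intramolecular vinylogous Mukaiyama aldol addition, closing the nine-membered oxacycle O–C1–C10–C9–C8–C7–C6–C5–C4 in a 9-exo-trig mode to give 17; the closest known reaction type is the silyl triflate/amine-mediated vinylogous aldol addition of butenolides to aldehydes followed by base-induced elimination to γ-alkylidene butenolides. DBU then removes the C6 proton of 17 and the furanolate expels the C5 silyloxide (E1cB), which creates the C5=C6 double bond. The two stereocenters made in the ring closure (C5 and C6) are left uncontrolled on purpose, because all four diastereomers of 17 converge once both carbons become sp2. The olefin geometry is set by the ring alone: only the isomer with C4 and C7 cis (5E) is a cis-cycloalkene of the nine-membered ring, whereas the other geometry would be a far more strained trans-cycloalkene in a ring that already contains the planar lactone and enol ether. The step needs ring closure to beat intermolecular aldol addition, which high dilution, the two preformed rigid rings (only five rotatable bonds in the forming ring) and the quaternary carbons C4 and C10 (Thorpe–Ingold effect) should secure. Site selectivity follows from the substrate: C11 is fully substituted so the silyloxyfuran can react only at C6, the aldehyde has no α-hydrogen, and the C13 oxygen is a silyl ether whose loss would give a cross-conjugated methylene lactone instead of the conjugated alkylidene lactone. C4, C8 and C10 are not touched.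

Step 12
Reactants: 18 (4S,8S,10S,5E)-8-acetoxy-13-[(tert-butyldimethylsilyl)oxy]-10-[(trimethylsilyl)oxy]-1,4-epoxygermacra-1,5,7(11)-trien-12,6-olide
Product: 19 (4S,8S,10S,5E)-8-acetoxy-10,13-dihydroxy-1,4-epoxygermacra-1,5,7(11)-trien-12,6-olide
Conditions: Bu4NF (3 equiv), AcOH (3 equiv), THF, 0 °C to rt
Reagents that add atoms: none
Why: Fluoride desilylation buffered with acetic acid should remove both silyl ethers without exposing the dienyl lactone to free alkoxide or the enol ether to strong acid; a shift of the acetyl group from O8 to O13 would be harmless, because step 13 acylates whichever non-tertiary hydroxyl is free.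

Step 13
Reactants: 19 (4S,8S,10S,5E)-8-acetoxy-10,13-dihydroxy-1,4-epoxygermacra-1,5,7(11)-trien-12,6-olide
Product: 20 (4S,8S,10S,5E)-8,13-diacetoxy-10-hydroxy-1,4-epoxygermacra-1,5,7(11)-trien-12,6-olide
Conditions: Ac2O, pyridine, CH2Cl2, 0 °C
Reagents that add atoms: acetic anhydride CC(=O)OC(C)=O
Why: Acylation of the primary allylic alcohol; the tertiary C10 hydroxyl should stay free without an acyl-transfer catalyst, which gives the target with its three stereocenters and the 5E olefin as set in steps 3, 4, 6 and 11.

## Compound list

1 | 4-[(tert-butyldimethylsilyl)oxy]but-2-yn-1-ol | OCC#CCO[Si](C)(C)C(C)(C)C | starting material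
2 | bromomagnesium (2Z)-3-(bromomagnesio)-4-[(tert-butyldimethylsilyl)oxy]-2-ethenylbut-2-en-1-olate | C=C/C(CO[Mg]Br)=C(\CO[Si](C)(C)C(C)(C)C)[Mg]Br | intermediate
3 | bis(bromomagnesium) salt of (2Z)-2-{[(tert-butyldimethylsilyl)oxy]methyl}-3-(hydroxymethyl)penta-2,4-dienoic acid | C=C/C(CO[Mg]Br)=C(\CO[Si](C)(C)C(C)(C)C)C(=O)O[Mg]Br | intermediate
4 | 3-{[(tert-butyldimethylsilyl)oxy]methyl}-4-ethenylfuran-2(5H)-one | C=CC1=C(CO[Si](C)(C)C(C)(C)C)C(=O)OC1 | intermediate
5 | 4-{[(tert-butyldimethylsilyl)oxy]methyl}-5-oxo-2,5-dihydrofuran-3-carbaldehyde | O=CC1=C(CO[Si](C)(C)C(C)(C)C)C(=O)OC1 | intermediate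
6 | 3-{[(tert-butyldimethylsilyl)oxy]methyl}-4-[(1S)-1-hydroxy-3-oxobutyl]furan-2(5H)-one | CC(=O)C[C@H](O)C1=C(CO[Si](C)(C)C(C)(C)C)C(=O)OC1 | intermediate
7 | [(2R)-2-methyloxiran-2-yl]methanol, (R)-2-methylglycidol | OC[C@]1(C)CO1 | starting material
8 | (2S)-2-methylpent-4-yne-1,2-diol | OC[C@](O)(C)CC#C | intermediate
9 | (2S)-2-methyl-1-[(triethylsilyl)oxy]pent-4-yn-2-ol | CC[Si](CC)(CC)OC[C@](O)(C)CC#C | intermediate
10 | dichloro{(4S)-4-(lithiooxy)-4-methyl-5-[(triethylsilyl)oxy]pent-1-yn-1-yl}cerium | CC[Si](CC)(CC)OC[C@](O[Li])(C)CC#C[Ce](Cl)Cl | intermediate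
11 | 3-{[(tert-butyldimethylsilyl)oxy]methyl}-4-[(1S,3S,7S)-1,3,7-trihydroxy-3,7-dimethyl-8-[(triethylsilyl)oxy]oct-4-yn-1-yl]furan-2(5H)-one | CC[Si](CC)(CC)OC[C@](O)(C)CC#C[C@@](C)(O)C[C@H](O)C1=C(CO[Si](C)(C)C(C)(C)C)C(=O)OC1 | intermediate
12 | (1S,3S,7S)-1-(4-{[(tert-butyldimethylsilyl)oxy]methyl}-5-oxo-2,5-dihydrofuran-3-yl)-3,7-dihydroxy-3,7-dimethyl-8-[(triethylsilyl)oxy]oct-4-yn-1-yl acetate | CC[Si](CC)(CC)OC[C@](O)(C)CC#C[C@@](C)(O)C[C@H](OC(C)=O)C1=C(CO[Si](C)(C)C(C)(C)C)C(=O)OC1 | intermediate
13 | (1S,3S)-1-(4-{[(tert-butyldimethylsilyl)oxy]methyl}-5-oxo-2,5-dihydrofuran-3-yl)-3-hydroxy-3-[(5S)-5-methyl-5-{[(triethylsilyl)oxy]methyl}-4,5-dihydrofuran-2-yl]butyl acetate | CC[Si](CC)(CC)OC[C@]1(C)CC=C(O1)[C@@](C)(O)C[C@H](OC(C)=O)C1=C(CO[Si](C)(C)C(C)(C)C)C(=O)OC1 | intermediate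
14 | (1S,3S)-1-(4-{[(tert-butyldimethylsilyl)oxy]methyl}-5-oxo-2,5-dihydrofuran-3-yl)-3-hydroxy-3-[(5S)-5-(hydroxymethyl)-5-methyl-4,5-dihydrofuran-2-yl]butyl acetate | OC[C@]1(C)CC=C(O1)[C@@](C)(O)C[C@H](OC(C)=O)C1=C(CO[Si](C)(C)C(C)(C)C)C(=O)OC1 | intermediate
15 | (1S,3S)-1-(4-{[(tert-butyldimethylsilyl)oxy]methyl}-5-oxo-2,5-dihydrofuran-3-yl)-3-[(5S)-5-formyl-5-methyl-4,5-dihydrofuran-2-yl]-3-hydroxybutyl acetate | O=C[C@]1(C)CC=C(O1)[C@@](C)(O)C[C@H](OC(C)=O)C1=C(CO[Si](C)(C)C(C)(C)C)C(=O)OC1 | intermediate
16 | (1S,3S)-1-(4-{[(tert-butyldimethylsilyl)oxy]methyl}-5-[(trimethylsilyl)oxy]furan-3-yl)-3-[(5S)-5-formyl-5-methyl-4,5-dihydrofuran-2-yl]-3-[(trimethylsilyl)oxy]butyl acetate | O=C[C@]1(C)CC=C(O1)[C@@](C)(O[Si](C)(C)C)C[C@H](OC(C)=O)c1coc(O[Si](C)(C)C)c1CO[Si](C)(C)C(C)(C)C | intermediate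
17 | (4S,8S,10S)-8-acetoxy-13-[(tert-butyldimethylsilyl)oxy]-5,10-bis[(trimethylsilyl)oxy]-1,4-epoxygermacra-1,7(11)-dien-12,6-olide, mixture of C5 and C6 diastereomers | CC(C)(C)[Si](C)(C)OCC1=C2C(C(O[Si](C)(C)C)[C@]3(C)CC=C(O3)[C@@](C)(O[Si](C)(C)C)C[C@@H]2OC(C)=O)OC1=O | intermediate
18 | (4S,8S,10S,5E)-8-acetoxy-13-[(tert-butyldimethylsilyl)oxy]-10-[(trimethylsilyl)oxy]-1,4-epoxygermacra-1,5,7(11)-trien-12,6-olide | CC(C)(C)[Si](C)(C)OCC1=C2/C(=C\[C@]3(C)CC=C(O3)[C@@](C)(O[Si](C)(C)C)C[C@@H]2OC(C)=O)OC1=O | intermediate
19 | (4S,8S,10S,5E)-8-acetoxy-10,13-dihydroxy-1,4-epoxygermacra-1,5,7(11)-trien-12,6-olide | OCC1=C2/C(=C\[C@]3(C)CC=C(O3)[C@@](C)(O)C[C@@H]2OC(C)=O)OC1=O | intermediate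
20 | (4S,8S,10S,5E)-8,13-diacetoxy-10-hydroxy-1,4-epoxygermacra-1,5,7(11)-trien-12,6-olide, CNP0144020.1 | CC(=O)OCC1=C2/C(=C\[C@]3(C)CC=C(O3)[C@@](C)(O)C[C@@H]2OC(C)=O)OC1=O | target

## Step count and least certain steps

Total step count: 13. Longest linear sequence: 11 steps (steps 1, 2, 3, 6, 7, 8, 9, 10, 11, 12, 13); the branch from 7 (steps 4 and 5) joins at step 6.

**Step 11 (key step).** Three processes may defeat it:
- intermolecular vinylogous aldol addition (oligomerisation) may outrun the nine-membered ring closure;
- ionisation at C1 or C10 by the silyl triflate may be followed by capture of the silyloxyfuran at C1, closing a six-membered carbocycle instead;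
- the furanolate may expel the C13 silyloxide in competition with the C5 silyloxide.

The fallback replaces the Lewis-acid aldol by an irreversible olefination at the same bond. It sets out from 12 and comes back at 19. Treatment of 12 with i-Pr3SiOTf/Et3N and then NBS at −78 °C should give the γ-bromolactone F1. A Michaelis–Arbuzov reaction with P(OMe)3 gives the γ-phosphonate F2. The conditions of steps 8, 9 and 10 then lead through the dihydrofuran phosphonate F3 and the primary alcohol F4 to the aldehyde phosphonate F5. An intramolecular Horner–Wadsworth–Emmons reaction (LiCl, DBU, MeCN, high dilution) should close the ring to the macrocyclic lactone F6, again with ring-enforced 5E geometry. Desilylation under the conditions of step 12 returns 19.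

**Step 6.** Proton transfer from the butenolide γ-position to the organometallic, and incomplete chelation control at C10, may lower yield and diastereoselectivity. The fallback postpones the lactone carbonyl so that no acidic butenolide is present during the addition. It sets out from 1 and comes back at 11. The carbomagnesiation of step 1 is quenched with I2 instead of CO2 to give the iodo dienol F7. Ozonolysis as in step 2 gives the iodo enal F8, and the aldol reaction of step 3 gives the aldol F9. Addition of reagent 10 (3.5 equiv, conditions of step 6) gives the propargylic diol F10. Carbonylative lactonisation of the vinyl iodide with the cis hydroxymethyl group (Pd(PPh3)4, CO 1 atm, K2CO3, THF, 50 °C) then delivers 11.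

**Step 8.** Ionisation of the tertiary propargylic C10 alcohol (Meyer–Schuster-type rearrangement), or acid-catalysed addition of a hydroxyl group to the newly formed enol ether, may occur in the presence of the cationic gold catalyst. The fallback forms the enol ether under basic conditions after the metal is gone. It sets out from 12 and comes back at 13. Hydroxyl-assisted hydration of the alkyne (Ph3PAuNTf2, THF/H2O 10:1) should give the cyclic hemiketal F11. Elimination through the C1 oxocarbenium ion (MsCl, Et3N, CH2Cl2, −20 °C to rt) gives 13; the only β-hydrogens are those on C2.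

**Step 3.** Insufficient enantioface discrimination, and self-condensation of the enolisable, electron-poor aldehyde during the slow amine-catalysed reaction, may erode C8. The fallback uses fast reagent-controlled allyl transfer instead of enamine catalysis. It sets out from 5 and comes back at 6. Allylboration at −78 °C with the si-face-selective antipode of B-methallyldiisopinocampheylborane (chair-like six-membered transition state, ethanolamine work-up) should give the homoallylic alcohol F12. Ozonolysis of its 1,1-disubstituted olefin (O3, CH2Cl2, −78 °C; Me2S) gives 6.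

## Further compounds

F1 | step 11 | γ-bromolactone: 12 carrying bromine on the lactone CH2 carbon C6 (C6 epimers) | CC[Si](CC)(CC)OC[C@](O)(C)CC#C[C@@](C)(O)C[C@H](OC(C)=O)C1=C(CO[Si](C)(C)C(C)(C)C)C(=O)OC1Br
F2 | step 11 | γ-phosphonate: 12 carrying a dimethoxyphosphoryl group on C6 (C6 epimers) | CC[Si](CC)(CC)OC[C@](O)(C)CC#C[C@@](C)(O)C[C@H](OC(C)=O)C1=C(CO[Si](C)(C)C(C)(C)C)C(=O)OC1P(=O)(OC)OC
F3 | step 11 | dihydrofuran phosphonate: 13 carrying a dimethoxyphosphoryl group on C6 | CC[Si](CC)(CC)OC[C@]1(C)CC=C(O1)[C@@](C)(O)C[C@H](OC(C)=O)C1=C(CO[Si](C)(C)C(C)(C)C)C(=O)OC1P(=O)(OC)OC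
F4 | step 11 | primary alcohol: 14 carrying a dimethoxyphosphoryl group on C6 | OC[C@]1(C)CC=C(O1)[C@@](C)(O)C[C@H](OC(C)=O)C1=C(CO[Si](C)(C)C(C)(C)C)C(=O)OC1P(=O)(OC)OC
F5 | step 11 | aldehyde phosphonate: 15 carrying a dimethoxyphosphoryl group on C6 | O=C[C@]1(C)CC=C(O1)[C@@](C)(O)C[C@H](OC(C)=O)C1=C(CO[Si](C)(C)C(C)(C)C)C(=O)OC1P(=O)(OC)OC
F6 | step 11 | (4S,8S,10S,5E)-8-acetoxy-13-[(tert-butyldimethylsilyl)oxy]-10-hydroxy-1,4-epoxygermacra-1,5,7(11)-trien-12,6-olide | CC(C)(C)[Si](C)(C)OCC1=C2/C(=C\[C@]3(C)CC=C(O3)[C@@](C)(O)C[C@@H]2OC(C)=O)OC1=O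
F7 | step 6 | (2Z)-4-[(tert-butyldimethylsilyl)oxy]-2-ethenyl-3-iodobut-2-en-1-ol | OC/C(C=C)=C(\I)CO[Si](C)(C)C(C)(C)C
F8 | step 6 | (2E)-4-[(tert-butyldimethylsilyl)oxy]-2-(hydroxymethyl)-3-iodobut-2-enal | OC/C(C=O)=C(\I)CO[Si](C)(C)C(C)(C)C
F9 | step 6 | (4S,5E)-7-[(tert-butyldimethylsilyl)oxy]-4-hydroxy-5-(hydroxymethyl)-6-iodohept-5-en-2-one | CC(=O)C[C@H](O)/C(CO)=C(/I)CO[Si](C)(C)C(C)(C)C
F10 | step 6 | open-chain vinyl iodide triol corresponding to 11 before carbonylation (C4, C8, C10 as in 11; iodine on C11 cis to the C6 hydroxymethyl group) | CC[Si](CC)(CC)OC[C@](O)(C)CC#C[C@@](C)(O)C[C@H](O)/C(CO)=C(/I)CO[Si](C)(C)C(C)(C)C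
F11 | step 8 | cyclic hemiketal: 13 with water added across C1=C2, hydroxyl on C1 (C1 anomers) | CC[Si](CC)(CC)OC[C@]1(C)CCC(O)(O1)[C@@](C)(O)C[C@H](OC(C)=O)C1=C(CO[Si](C)(C)C(C)(C)C)C(=O)OC1
F12 | step 3 | 3-{[(tert-butyldimethylsilyl)oxy]methyl}-4-[(1S)-1-hydroxy-3-methylbut-3-en-1-yl]furan-2(5H)-one | CC(=C)C[C@H](O)C1=C(CO[Si](C)(C)C(C)(C)C)C(=O)OC1
A1 | alternative 1 | (3S)-3-[(5S)-5-{(E)-[4-(acetoxymethyl)-3-iodo-5-oxofuran-2(5H)-ylidene]methyl}-5-methyl-4,5-dihydrofuran-2-yl]-3-hydroxybutanal | CC(=O)OCC1=C(I)/C(=C\[C@]3(C)CC=C(O3)[C@@](C)(O)CC=O)OC1=O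
A2 | alternative 2 | cadinene-type octalin: methyl 3-acetoxy-2-[2-acetoxy-4,7-dihydroxy-4,7-dimethyl-3,4,5,6,7,8-hexahydronaphthalen-1(2H)-ylidene]propanoate, C4, C8 and C10 configured as in 20, ester cis to C6 | COC(=O)/C(COC(C)=O)=C1/[C@@H](OC(C)=O)C[C@](C)(O)C2=C1C[C@@](C)(O)CC2
A3 | alternative 2 | ten-membered 1,6-dione from cleavage of the C1=C6 bond of A2, C4, C8 and C10 configured as in 20 | COC(=O)/C(COC(C)=O)=C1/[C@@H](OC(C)=O)C[C@](C)(O)C(=O)CC[C@](C)(O)CC1=O
A4 | alternative 3 | (1S,3S)-1-[4-(acetoxymethyl)-2-[(Z)-bromomethylidene]-5-oxo-2,5-dihydrofuran-3-yl]-3-hydroxy-3-(5-methylfuran-2-yl)butyl acetate | Cc1ccc(o1)[C@@](C)(O)C[C@H](OC(C)=O)C1=C(COC(C)=O)C(=O)O/C1=C\Br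
A5 | alternative 3 | exo-fused oxanorbornene cycloadduct of A4 (new bonds C4–C5 and C1–C6, bromine endo on C5), C4, C8 and C10 configured as in 20 | C[C@@]12C=C[C@]3(O1)[C@@](C)(O)C[C@H](OC(C)=O)C4=C(COC(C)=O)C(=O)O[C@@]43[C@@H]2Br
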